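the same everywhere: starting complex 0.62 M

| charge | incoming ligand | remark | time |
|---|---|---|---|
| oak | 0.19 M | run made earlier |  |
| alder | 1.1 M | run made earlier |  |
| midnight | 0.310 M |  | 30 min |
| summer | 0.930 M |  | 30 min |
| winter | 1.24 M |  | 30 min |

| run | time / min | complex with three exchanged / % | complex with two exchanged / % | starting complex / % |
|---|---|---|---|---|
| oak | 2.50 | 0 | 0.2 | 75.1 |
| oak | 8.00 | 0.2 | 0 | 66.6 |
| oak | 15.0 | 0.9 | 1.3 | 63.7 |
| oak | 20.0 | 0 | 1.2 | 62.5 |
| oak | 30.0 | 0 | 0.1 | 59.4 |
| alder | 2.50 | 2.4 | 9.3 | 16.4 |
| alder | 5.00 | 1.9 | 6.5 | 6.3 |
| alder | 8.00 | 0.9 | 5.0 | 2.1 |
| alder | 15.0 | 0.8 | 3.3 | 0 |
| alder | 30.0 | 0 | 0.2 | 0 |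

(standard deviation of a reading: 0.5 percentage points)

1. which of these holds the largest part of the starting complex at the end of midnight (complex with one exchanged / complex with two exchanged / starting complex / complex with three exchanged / complex with four exchanged)
2. which of these holds the largest part of the starting complex at the end of summer (complex with one exchanged / complex with two exchanged / starting complex / complex with three exchanged / complex with four exchanged)
3. which of these holds the largest part of the starting complex at the end of winter (complex with one exchanged / complex with two exchanged / starting complex / complex with three exchanged / complex with four exchanged)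
4. amount of complex with three exchanged at the end of summer, in percent of the starting complex charged



The constants come first, and the readings give me one of them as a reading: in alder the starting complex falls from 16.4% at 2.50 min to 6.3% at 5.00 min, a pseudo-first-order constant of 0.383 min⁻¹. I take that constant to go with the 0.480 M of incoming ligand charged beyond one-for-one, so the 0.310 M beyond it in summer gives 7.41 lifetimes in 30 min, and I expect about 0.0602% of the starting complex there.

What I count is the turnovers on offer, the incoming ligand charged per starting complex charged, which is 1.50 for summer. Oak shows what one turnover does: by 8.00 min it has lost 0.207 M of starting complex to 0.19 M of ligand, about one for one. With this main step alone, midnight, offering 0.500, keeps 50.0% of its starting complex, the ligand being the limiting reagent.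

Oak then adds a second process, a drift of 7.2 percentage points from 8.00 min to 30.0 min. Taking the same off midnight leaves me 42.8% of its starting complex by my reckoning.

The rest is the onward exchange. Alder, offering 1.77, reads its complex with two exchanged down from 9.3% to 0.2% and its complex with three exchanged down from 2.4% to 0% between 2.50 min and 30.0 min. I read this as nothing feeding them late in alder, so I take it that the complex with one exchanged has left too, in alder and in the flasks I am asked about, and that what went onward ends with four exchanged. Each complex reaching that form takes 3 turnovers beyond the first, which gives me an estimated ceiling near 16.7% for summer and near 33.3% for winter. I therefore commit to the starting complex in midnight, which offers fewer than one turnover per starting complex, to the complex with four exchanged in summer and in winter, and to under 1% of the complex with three exchanged at the end of summer, since alder reads 0.8% at 15.0 min.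

The forecast differs on the choices, naming complex with one exchanged for midnight, complex with one exchanged for summer and complex with one exchanged for winter, with 0.2% for the amount, on the ground that “the mixture is probably mostly monoexchanged”.

The flasks give starting complex at 45.5% in midnight, complex with four exchanged at 9.56% in summer, complex with four exchanged at 16.7% in winter, and 0.658% of the complex with three exchanged at the end of summer.

    starting complex + incoming ligand → leaving ligand + complex with one exchanged (k = 0.0180 M⁻¹ s⁻¹)
    complex with one exchanged + incoming ligand → leaving ligand + complex with two exchanged (k = 0.0134 M⁻¹ s⁻¹)
    complex with two exchanged + incoming ligand → leaving ligand + complex with three exchanged (k = 0.00657 M⁻¹ s⁻¹)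
    complex with three exchanged + incoming ligand → leaving ligand + complex with four exchanged (k = 0.0220 M⁻¹ s⁻¹)
    2 starting complex → homo dimer (k = 1.05 × 10⁻⁴ M⁻¹ s⁻¹)
    complex with one exchanged → side product (k = 0.0500 s⁻¹)

The side product, which no reading showed, holds 87.5% of the starting complex charged in summer at 30.0 min. Of the 1.50 turnovers on offer there, 1.30 are used, with 13% of the ligand still unbound. A neighbour flask, summer with 0.23 M of incoming ligand, offers 0.371 turnovers, fewer than one per starting complex, and its starting complex stands at 55.0% at 30.0 min.

All runs are simulated for substances that don't exist.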